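- The shift chemist asked me whether the next run should stand for 2.0 h, as in spring, or for 3.0 h, as at midnight, so I reckoned what the longer time would buy.

| flask | substrate | gas phase | time |
|---|---|---|---|
| spring | 1.0 M | 200 mM (held) | 2.0 h |
| midnight | 1.0 M | 200 mM (held) | 3.0 h |

- which of these there is most of at the end, counted by the substrate in it, spring (substrate / target)
- which of these there is most of at the end, counted by the substrate in it, midnight (substrate / target)
- how much there is at the end of the one of these that leads, in percent of the substrate charged: spring
- how much there is at the end of the one of these that leads, in percent of the substrate charged: midnight

    gas phase ⇌ dissolved gas, rate k1*(csat - [dissolved gas]) (k1 = 0.00143 s⁻¹, csat = 200 mM)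
    substrate + dissolved gas ⇌ target (K2 = 1.87 L mol⁻¹, k2 = 0.00210 L mol⁻¹ s⁻¹)

- at the start none of the gas is dissolved
- run time (spring): 2.0 h

- I took the far end first: with dissolved gas at 200 mM, step two's equilibrium puts target over substrate at 0.374, so 72.8% of the charged substrate remains. I called this share, left at equilibrium with the gas at its saturation level, the equilibrium floor; it is the mark of thermodynamic control.
- At the near end, gas crossed with a time of 11.7 min; close to the floor, with dissolved gas at 200 mM, step two relaxed with a time of 10.8 min.
- Substrate also drew the gas away as it arrived, so I joined the two ends. I summed the first-order constants of transfer, of uptake of gas by substrate at the floor, and of relaxation, then divided by the product of the transfer and relaxation constants, which gave an estimated slow time of 34.0 min.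
- Letting the starting gap above the floor decay over that time left 0.8 percentage points in spring and 0.14 points at midnight. I therefore committed to substrate at 73.6% and 72.9%, with more substrate than target, and the longer run bought 0.66 points.
- The forecast named substrate and substrate as leading, at 73.3% (range 72.8% to 74.5%) in spring and 72.9% (range 72.6% to 73.4%) at midnight, saying that substrate “stays ahead of target at both times”. Its spring figure differed from mine.
- The simulation gave substrate leading at 73.4% in spring and substrate leading at 72.9% at midnight.
- Spring ended 0.6 points above the equilibrium floor and midnight 0.100 points above it, so the longer time moved substrate by 0.50 points, and I kept the spring time. For the midnight flask read at 50 min, floor plus gap gave 79.1%, and the flask held 79.0%. The floor exists because of the backward run from target to substrate and dissolved gas: with that run taken away, the lead turned to target and spring substrate ended at 19.7% instead of 73.4%.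

The numbers are those of an exercise; the result is computed.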